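The runs are calculated for an exercise.

The time of a reading moved the ratio r of side product to target little in the larch run, where r was 1.33 at 4.00 min and 1.19 at 30.0 min. So I pooled each run's readings and looked for what does move r, the selectivity, between runs.

| setting | larch | cedar | ash | flask |
|---|---|---|---|---|
| substrate | 0.025 M | 0.10 M | 0.050 M | 0.050 M |
| partner | 0.0475 M | 0.0475 M | 0.024 M | 0.0475 M |
| remark | run made earlier | run made earlier | run made earlier |  |
| time |  |  |  | 30 min |

- larch (time / min: side product / %, target / %, substrate / %): 4.00: 32, 24, 8; 10.0: 47, 35, 2; 20.0: 52, 40, 2; 30.0: 50, 42, 1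
- cedar (time / min: side product / %, target / %, substrate / %): 8.00: 8, 17, 7; 15.0: 8, 22, 4; 25.0: 10, 24, 2; 30.0: 7, 25, 1
- ash (time / min: side product / %, target / %, substrate / %): 2.50: 3, 8, 21; 6.00: 3, 17, 12; 12.0: 11, 24, 7; 30.0: 5, 29, 2

(scatter of a reading: 1.5 percentage points)



1. ratio of side product to target at 15 s
2. ratio of side product to target at 2.5 min
3. ratio of side product to target at 30 min

Let ρ be the charged partner over the charged substrate, and g the pooled r divided by ρ. I reckoned g in two independent ways.

Larch has ρ = 1.90 and pooled r = 1.28, which gives g = 0.676.

Cedar and ash, taken as a pair, have pooled r of 0.375 and 0.282. Their summed r over summed ρ gives 0.688, so the two ways agree, and they rest on different runs.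

Taken singly, though, cedar gives 0.789 and ash 0.588. These two runs stand at ρ = 0.475 and 0.480, so ρ does not carry r by itself, and g is no constant. I kept the larch value as a working figure, with that split standing against it.

For the flask, g gives r = 0.642. I committed to that at 2.5 min and 30 min. It carries no clock, and 15 s lies earlier than any reading, so I gave it no weight there.

The forecast stood at 0.7, 0.68 and 0.6, above my flat figure early and below it late, on the ground that “Early ratios tend slightly higher”.

The flask gave r = 1.05 at 15 s, 0.710 at 2.5 min and 0.560 at 30 min.

    partner + intermediate A ⇌ intermediate B (K = 7.00 M⁻¹, k = 0.630 M⁻¹ s⁻¹)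
    substrate + partner ⇌ intermediate A (K = 220 M⁻¹, k = 7.70 M⁻¹ s⁻¹)
    2 substrate → self-condensation product (k = 0.220 M⁻¹ s⁻¹)
    partner + intermediate A → side product (k = 0.150 M⁻¹ s⁻¹)
    intermediate A → target (k = 0.00220 s⁻¹)

In the flask, side product and target stood level at 0.295 min, each at 2.07%. My g-based figure of 0.642 lay between the flask's values at 2.5 min and 30 min. For a neighbouring flask charged with 0.030 M of substrate, g gives r = 1.07, and that flask gave 0.956 at 30 min.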